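**Retrosynthetic overview**

- The strategy rests on ring B: C1–C5 all carry oxygen and C6 is the only C–H. C2 (O–ring C) and C3–C5 (OH) correspond to the four carbons of squaric acid; C1 (O–ring A) and C6–H correspond to a terminal aryl ethynyl ether.
- Key disconnection: Danheiser benzannulation of 4-silyloxycyclobutenone 11 with ynol ether 22, making C5–C6, C1–C2 and then C4–C5. Both diaryl ether C–O bonds are in place before ring B exists.
- Cyclobutenone 11: squaric acid → squaryl dichloride → benzyl ester chloride → ring C aryl ester → regioselective hydride reduction → silyl ether.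
- Ynol ether 22: phloroglucinol → 2,4,6-tris(benzyloxy)phenol → dichlorovinyl ether (trichloroethylene) → n-BuLi.
- Ring order: rings A and C are purchased arenes, the four-membered ring is purchased as squaric acid, and ring B is formed last; desilylation and hydrogenolysis finish the route.

Key step: step 15

Remark: ring B is numbered C1 (O–ring A), C2 (O–ring C), C3–C5 (OH), C6 (H). The target is achiral; 10, 11, 24 and 26 are racemic.

**Ring C phenol**

Step 1
Reactants: 1 3,4,5-trihydroxybenzaldehyde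
Product: 2 3,4,5-tris(benzyloxy)benzaldehyde
Conditions: BnBr (3.3 equiv), K2CO3, DMF, 60 °C, N2
Reagents that add atoms: benzyl bromide, BrCc1ccccc1
Why: Williamson etherification of the three phenoxides under carbonate in DMF, with the aldehyde inert and nitrogen protecting the pyrogallol unit from air oxidation.

Step 2
Reactants: 2 3,4,5-tris(benzyloxy)benzaldehyde
Product: 3 3,4,5-tris(benzyloxy)phenyl formate
Conditions: mCPBA (1.3 equiv), CH2Cl2, 0 °C to rt
Reagents that add atoms: mCPBA, OOC(=O)c1cccc(Cl)c1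
Why: Baeyer–Villiger oxidation in which the electron-rich aryl group (para benzyloxy) migrates in preference to hydride, so the formate should form rather than the acid.

Step 3
Reactants: 3 3,4,5-tris(benzyloxy)phenyl formate
Product: 4 3,4,5-tris(benzyloxy)phenol
Conditions: K2CO3 (0.1 equiv), MeOH/THF, 0 °C to rt, degassed
Reagents that add atoms: none
Why: Base-catalysed transesterification of an activated aryl formate to methanol, which leaves the benzyl ethers untouched.

**Cyclobutenone from squaric acid**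

Step 4
Reactants: 5 squaric acid
Product: 6 3,4-dichlorocyclobut-3-ene-1,2-dione (squaryl dichloride)
Conditions: (COCl)2 (2.2 equiv), DMF (cat.), CH2Cl2, rt to 40 °C
Reagents that add atoms: oxalyl chloride, O=C(Cl)C(Cl)=O
Why: Vilsmeier-type activation converts the two vinylogous carboxylic acid hydroxyls into vinylogous acid chlorides, the standard preparation of this dichloride.

Step 5
Reactants: 6 squaryl dichloride; 7 benzyl alcohol
Product: 8 3-(benzyloxy)-4-chlorocyclobut-3-ene-1,2-dione
Conditions: 7 (1.0 equiv), i-Pr2NEt (1.0 equiv), CH2Cl2, −78 to −40 °C; used without chromatography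
Reagents that add atoms: none
Why: Addition–elimination at a vinylogous acid chloride; the first alkoxy donor lowers the electrophilicity of the remaining C–Cl, so one equivalent of alcohol at low temperature should stop at the monoester.

Step 6
Reactants: 8 3-(benzyloxy)-4-chlorocyclobut-3-ene-1,2-dione; 4 3,4,5-tris(benzyloxy)phenol
Product: 9 3-(benzyloxy)-4-[3,4,5-tris(benzyloxy)phenoxy]cyclobut-3-ene-1,2-dione
Conditions: 4 (1.0 equiv), i-Pr2NEt (1.05 equiv), CH2Cl2, −40 to 0 °C, anhydrous
Reagents that add atoms: none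
Why: Second addition–elimination in which chloride leaves far more readily than benzyloxide, so the ring C–O–C2 bond is made without a metal; one equivalent of phenol avoids exchange of the benzyl ester.

Step 7
Reactants: 9 mixed benzyl aryl squarate
Product: 10 3-(benzyloxy)-4-hydroxy-2-[3,4,5-tris(benzyloxy)phenoxy]cyclobut-2-en-1-one (racemic)
Conditions: LiAlH(OtBu)3 (1.05 equiv), THF, −78 °C; aq. potassium sodium tartrate, 0 °C (no acid)
Reagents that add atoms: none
Why: 1,2-reduction of a squarate diester by a bulky alkoxyaluminium hydride, expected at the carbonyl next to the benzyloxy carbon because its vinylogous donor is the weaker aryloxy oxygen; the carbinol centre forms as the racemate, which suffices since it becomes aromatic in step 15, and the regiochemistry is to be confirmed by HMBC with any isomer removed here.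

Step 8
Reactants: 10 hydroxycyclobutenone
Product: 11 3-(benzyloxy)-4-(tert-butyldimethylsilyloxy)-2-[3,4,5-tris(benzyloxy)phenoxy]cyclobut-2-en-1-one (racemic)
Conditions: TBSOTf (1.2 equiv), 2,6-lutidine (1.5 equiv), CH2Cl2, −78 °C
Reagents that add atoms: tert-butyldimethylsilyl triflate, CC(C)(C)[Si](C)(C)OS(=O)(=O)C(F)(F)F
Why: Silylation of a secondary alcohol with a silyl triflate and a hindered pyridine avoids the acid that would eliminate benzyl alcohol, and the silyl ether prevents the later ketene from closing to a butenolide.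

**Ring A ynol ether**

Step 9
Reactants: 12 phloroglucinol
Product: 13 1,3,5-tris(benzyloxy)benzene
Conditions: BnBr (3.3 equiv), K2CO3, DMF, rt to 50 °C, N2; crystallisation
Reagents that add atoms: benzyl bromide, BrCc1ccccc1
Why: Williamson etherification in a dipolar aprotic solvent, which favours O- over C-alkylation of phloroglucinol; C-benzylated by-products should be removable by crystallisation.

Step 10
Reactants: 13 1,3,5-tris(benzyloxy)benzene
Product: 15 2,4,6-tris(benzyloxy)benzaldehyde, via aryl iminium salt 14 (not isolated)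
Conditions: POCl3 (1.2 equiv), DMF, 0 °C to rt; then ice/H2O, rt
Reagents that add atoms: N,N-dimethylformamide, CN(C)C=O; water, O
Why: Vilsmeier–Haack formylation of a strongly activated arene whose three free positions are equivalent; the iminium group deactivates the ring against a second attack and is hydrolysed on work-up.

Step 11
Reactants: 15 2,4,6-tris(benzyloxy)benzaldehyde
Product: 16 2,4,6-tris(benzyloxy)phenyl formate
Conditions: mCPBA (1.3 equiv), CH2Cl2, 0 °C to rt
Reagents that add atoms: mCPBA, OOC(=O)c1cccc(Cl)c1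
Why: Baeyer–Villiger oxidation with migration of the aryl group bearing two ortho and one para alkoxy donors; the formate also shields the very electron-rich phenol from over-oxidation.

Step 12
Reactants: 16 2,4,6-tris(benzyloxy)phenyl formate
Product: 17 2,4,6-tris(benzyloxy)phenol
Conditions: K2CO3 (0.1 equiv), MeOH/THF, 0 °C, degassed, argon
Reagents that add atoms: none
Why: Catalytic methanolysis of the aryl formate under oxygen-free conditions, since this phenol oxidises readily in air.

Step 13
Reactants: 17 2,4,6-tris(benzyloxy)phenol; 18 trichloroethylene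
Product: 19 (E)-1,2-dichlorovinyl 2,4,6-tris(benzyloxy)phenyl ether
Conditions: KH (1.2 equiv), THF/DMF, 0 °C; then 18 (1.5 equiv), 0 to 40 °C
Reagents that add atoms: none
Why: Base-induced loss of HCl from trichloroethylene gives dichloroacetylene, to which the potassium phenoxide adds with anti protonation (O and H trans, hence E); this small linear electrophile tolerates the two ortho benzyloxy groups.

Step 14
Reactants: 19 (E)-1,2-dichlorovinyl aryl ether
Product: 22 ethynyl 2,4,6-tris(benzyloxy)phenyl ether, via chloroethynyl ether 20 (not isolated), via lithium aryloxyacetylide 21 (not isolated)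
Conditions: n-BuLi (2.3 equiv), THF, −78 °C; then MeOH, −78 °C; cold work-up, kept as a cold dilute toluene solution and used at once
Reagents that add atoms: none
Why: Vinyl deprotonation and β-elimination give the chloroalkyne, chlorine–lithium exchange gives the acetylide and methanol protonates it, the standard conversion of 1,2-dichlorovinyl ethers into ynol ethers; −78 °C spares the benzyl ethers.

**Benzannulation and deprotection**

Step 15
Reactants: 11 4-silyloxycyclobutenone; 22 aryl ethynyl ether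
Product: 27 3-(benzyloxy)-2-(tert-butyldimethylsilyloxy)-5-[2,4,6-tris(benzyloxy)phenoxy]-4-[3,4,5-tris(benzyloxy)phenoxy]phenol, via vinylketene 23 (not isolated), via 4-vinylcyclobutenone 24 (not isolated), via dienylketene 25 (not isolated), via cyclohexadienone 26 (not isolated)
Conditions: 11 added slowly to 22 (2.0 equiv), degassed toluene, 80 °C, then 110 °C, sealed vessel, argon
Reagents that add atoms: none
Why: Proposed new method: heat should open 11 by conrotatory four-electron cleavage (silyloxy group turning outward) to vinylketene 23, whose ketene C=C adds across the ynol ether in a (2+2) step to give 24; a second four-electron opening to 25 and a six-electron disrotatory closure give dienone 26, which enolises to phenol 27. The closest known reaction type is the Danheiser benzannulation of 4-unsubstituted or 4-alkyl cyclobutenones with alkoxy- and siloxyalkynes, supported by the thermal opening of squarate-derived 4-oxycyclobutenones in Moore-type ring expansions; the new element is intermolecular capture of a trioxygenated vinylketene by an aryl ethynyl ether. Ring B is the only ring closed: C5–C6 and C1–C2 form in the cycloaddition and C4–C5 in the six-electron electrocyclisation, which enlarges the four-membered ring by two carbons. No stereocentre remains, because the carbinol carbon of 11 and the quaternary carbon of 24 both become aromatic carbons. The step needs the alkyne orientation that places the ring A aryloxy carbon beside the ring C aryloxy carbon, and (2+2) rather than (4+2) capture; the oxygen-polarised ynol ether (nucleophilic at its CH terminus) attacking the electrophilic ketene carbon should secure both, and the outward preference of the ring C aryloxy donor in 24 turns the vinyl group inward as the closure requires. The 4-oxygen donor lowers the opening temperature, the silyl ether blocks butenolide formation, and an aryl ynol ether has no β-hydrogen for retro-ene loss of ketene.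

Step 16
Reactants: 27 silyl-protected triaryl diether phenol
Product: 28 3-(benzyloxy)-5-[2,4,6-tris(benzyloxy)phenoxy]-4-[3,4,5-tris(benzyloxy)phenoxy]benzene-1,2-diol
Conditions: TBAF (1.1 equiv), AcOH (1.5 equiv), THF, 0 °C, argon
Reagents that add atoms: none
Why: Fluoride cleavage of an aryl silyl ether, buffered with acetic acid so that the electron-rich catechol is never present as an air-sensitive phenoxide.

Step 17
Reactants: 28 heptabenzyl catechol
Product: 29 5-(2,4,6-trihydroxyphenoxy)-4-(3,4,5-trihydroxyphenoxy)benzene-1,2,3-triol (target CNP0018317.0)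
Conditions: H2 (1 atm), Pd/C (10 %), THF/MeOH, rt; filtration and size-exclusion purification under argon with degassed solvents
Reagents that add atoms: none
Why: Hydrogenolysis of the seven benzyl aryl ethers over Pd/C, under which the two diaryl ether bonds are inert; oxygen is excluded because the free polyphenol oxidises easily.

**Compound list**

1 | 3,4,5-trihydroxybenzaldehyde | O=Cc1cc(O)c(O)c(O)c1 | starting material
2 | 3,4,5-tris(benzyloxy)benzaldehyde | O=Cc1cc(OCc2ccccc2)c(OCc2ccccc2)c(OCc2ccccc2)c1 | intermediate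
3 | 3,4,5-tris(benzyloxy)phenyl formate | O=COc1cc(OCc2ccccc2)c(OCc2ccccc2)c(OCc2ccccc2)c1 | intermediate
4 | 3,4,5-tris(benzyloxy)phenol | Oc1cc(OCc2ccccc2)c(OCc2ccccc2)c(OCc2ccccc2)c1 | intermediate
5 | squaric acid | OC1=C(O)C(=O)C1=O | starting material
6 | 3,4-dichlorocyclobut-3-ene-1,2-dione | O=C1C(=O)C(Cl)=C1Cl | intermediate
7 | benzyl alcohol | OCc1ccccc1 | starting material
8 | 3-(benzyloxy)-4-chlorocyclobut-3-ene-1,2-dione | O=C1C(=O)C(OCc2ccccc2)=C1Cl | intermediate
9 | 3-(benzyloxy)-4-[3,4,5-tris(benzyloxy)phenoxy]cyclobut-3-ene-1,2-dione | O=C1C(=O)C(OCc2ccccc2)=C1Oc1cc(OCc2ccccc2)c(OCc2ccccc2)c(OCc2ccccc2)c1 | intermediate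
10 | 3-(benzyloxy)-4-hydroxy-2-[3,4,5-tris(benzyloxy)phenoxy]cyclobut-2-en-1-one (racemic) | O=C1C(Oc2cc(OCc3ccccc3)c(OCc3ccccc3)c(OCc3ccccc3)c2)=C(OCc2ccccc2)C1O | intermediate
11 | 3-(benzyloxy)-4-(tert-butyldimethylsilyloxy)-2-[3,4,5-tris(benzyloxy)phenoxy]cyclobut-2-en-1-one (racemic) | O=C1C(Oc2cc(OCc3ccccc3)c(OCc3ccccc3)c(OCc3ccccc3)c2)=C(OCc2ccccc2)C1O[Si](C)(C)C(C)(C)C | intermediate
12 | phloroglucinol | Oc1cc(O)cc(O)c1 | starting material
13 | 1,3,5-tris(benzyloxy)benzene | c1c(OCc2ccccc2)cc(OCc2ccccc2)cc1OCc1ccccc1 | intermediate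
14 | N,N-dimethyl-[2,4,6-tris(benzyloxy)phenyl]methaniminium dichlorophosphate | C[N+](C)=Cc1c(OCc2ccccc2)cc(OCc2ccccc2)cc1OCc1ccccc1.[O-]P(=O)(Cl)Cl | intermediate
15 | 2,4,6-tris(benzyloxy)benzaldehyde | O=Cc1c(OCc2ccccc2)cc(OCc2ccccc2)cc1OCc1ccccc1 | intermediate
16 | 2,4,6-tris(benzyloxy)phenyl formate | O=COc1c(OCc2ccccc2)cc(OCc2ccccc2)cc1OCc1ccccc1 | intermediate
17 | 2,4,6-tris(benzyloxy)phenol | Oc1c(OCc2ccccc2)cc(OCc2ccccc2)cc1OCc1ccccc1 | intermediate
18 | trichloroethylene | ClC=C(Cl)Cl | starting material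
19 | (E)-1,2-dichlorovinyl 2,4,6-tris(benzyloxy)phenyl ether | Cl/C=C(/Cl)Oc1c(OCc2ccccc2)cc(OCc2ccccc2)cc1OCc1ccccc1 | intermediate
20 | chloroethynyl 2,4,6-tris(benzyloxy)phenyl ether | ClC#COc1c(OCc2ccccc2)cc(OCc2ccccc2)cc1OCc1ccccc1 | intermediate
21 | lithium [2,4,6-tris(benzyloxy)phenoxy]acetylide | [Li]C#COc1c(OCc2ccccc2)cc(OCc2ccccc2)cc1OCc1ccccc1 | intermediate
22 | ethynyl 2,4,6-tris(benzyloxy)phenyl ether | C#COc1c(OCc2ccccc2)cc(OCc2ccccc2)cc1OCc1ccccc1 | intermediate
23 | (Z)-3-(benzyloxy)-4-(tert-butyldimethylsilyloxy)-2-[3,4,5-tris(benzyloxy)phenoxy]buta-1,3-dien-1-one (vinylketene) | O=C=C(Oc1cc(OCc2ccccc2)c(OCc2ccccc2)c(OCc2ccccc2)c1)/C(OCc1ccccc1)=C/O[Si](C)(C)C(C)(C)C | intermediate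
24 | 4-[(Z)-1-(benzyloxy)-2-(tert-butyldimethylsilyloxy)vinyl]-3-[2,4,6-tris(benzyloxy)phenoxy]-4-[3,4,5-tris(benzyloxy)phenoxy]cyclobut-2-en-1-one (racemic) | O=C1C=C(Oc2c(OCc3ccccc3)cc(OCc3ccccc3)cc2OCc2ccccc2)C1(Oc1cc(OCc2ccccc2)c(OCc2ccccc2)c(OCc2ccccc2)c1)/C(OCc1ccccc1)=C/O[Si](C)(C)C(C)(C)C | intermediate
25 | (3Z,5Z)-5-(benzyloxy)-6-(tert-butyldimethylsilyloxy)-3-[2,4,6-tris(benzyloxy)phenoxy]-4-[3,4,5-tris(benzyloxy)phenoxy]hexa-1,3,5-trien-1-one (dienylketene) | O=C=C/C(Oc1c(OCc2ccccc2)cc(OCc2ccccc2)cc1OCc1ccccc1)=C(Oc1cc(OCc2ccccc2)c(OCc2ccccc2)c(OCc2ccccc2)c1)\C(OCc1ccccc1)=C\O[Si](C)(C)C(C)(C)C | intermediate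
26 | 5-(benzyloxy)-6-(tert-butyldimethylsilyloxy)-3-[2,4,6-tris(benzyloxy)phenoxy]-4-[3,4,5-tris(benzyloxy)phenoxy]cyclohexa-2,4-dien-1-one (racemic) | O=C1C=C(Oc2c(OCc3ccccc3)cc(OCc3ccccc3)cc2OCc2ccccc2)C(Oc2cc(OCc3ccccc3)c(OCc3ccccc3)c(OCc3ccccc3)c2)=C(OCc2ccccc2)C1O[Si](C)(C)C(C)(C)C | intermediate
27 | 3-(benzyloxy)-2-(tert-butyldimethylsilyloxy)-5-[2,4,6-tris(benzyloxy)phenoxy]-4-[3,4,5-tris(benzyloxy)phenoxy]phenol | Oc1cc(Oc2c(OCc3ccccc3)cc(OCc3ccccc3)cc2OCc2ccccc2)c(Oc2cc(OCc3ccccc3)c(OCc3ccccc3)c(OCc3ccccc3)c2)c(OCc2ccccc2)c1O[Si](C)(C)C(C)(C)C | intermediate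
28 | 3-(benzyloxy)-5-[2,4,6-tris(benzyloxy)phenoxy]-4-[3,4,5-tris(benzyloxy)phenoxy]benzene-1,2-diol | Oc1cc(Oc2c(OCc3ccccc3)cc(OCc3ccccc3)cc2OCc2ccccc2)c(Oc2cc(OCc3ccccc3)c(OCc3ccccc3)c(OCc3ccccc3)c2)c(OCc2ccccc2)c1O | intermediate
29 | 5-(2,4,6-trihydroxyphenoxy)-4-(3,4,5-trihydroxyphenoxy)benzene-1,2,3-triol (CNP0018317.0) | Oc1cc(O)c(Oc2cc(O)c(O)c(O)c2Oc2cc(O)c(O)c(O)c2)c(O)c1 | target

**Step count**

Total step count: 17.
Longest linear sequence: 9 steps (12 to 29 through steps 9–17; the line from 1 through steps 1–3, 6–8 and 15–17 is equally long).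

**Steps most likely to fail**

1. Step 15 (the proposed benzannulation). The vinylketene may dimerise, may be captured in a (4+2) sense or with the opposite alkyne orientation, or the ynol ether may oligomerise faster than it traps the ketene. The fallback uses known Ullmann ether chemistry on a preformed ring B; it sets out from aldehyde 2 (with 4 and 13 as partners) and comes back at target 29. Bromination of 2 ortho to the formyl group (NBS, MeCN) would give 2-bromo-3,4,5-tris(benzyloxy)benzaldehyde F1. Ullmann coupling of F1 with phenol 4 (CuI, N,N-dimethylglycine, Cs2CO3, dioxane, 90 °C; the ortho formyl group activates the bromide) would give 3,4,5-tris(benzyloxy)-2-[3,4,5-tris(benzyloxy)phenoxy]benzaldehyde F2. Baeyer–Villiger oxidation (mCPBA) would give 3,4,5-tris(benzyloxy)-2-[3,4,5-tris(benzyloxy)phenoxy]phenyl formate F3, and methanolysis would give 3,4,5-tris(benzyloxy)-2-[3,4,5-tris(benzyloxy)phenoxy]phenol F4, whose new hydroxyl sits on C1 of ring B. Iodination of 13 (NIS, MeCN) would give 2-iodo-1,3,5-tris(benzyloxy)benzene F5. A second Ullmann coupling of F4 with F5 (CuI, picolinic acid, K3PO4, DMSO, 100 °C) would give 1,2,3-tris(benzyloxy)-5-[2,4,6-tris(benzyloxy)phenoxy]-4-[3,4,5-tris(benzyloxy)phenoxy]benzene F6. Hydrogenolysis of F6 under the conditions of step 17 returns to 29.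

2. Step 7 (hydride reduction of the mixed squarate). Hydride may discriminate poorly between the two carbonyl groups, or may add in a conjugate sense and expel the aryloxide. The fallback removes the regiochemical question by symmetry; it sets out from dichloride 6 and phenol 4 and comes back at 11. Two equivalents of 4 with i-Pr2NEt would give bis[3,4,5-tris(benzyloxy)phenyl] squarate F7. Reduction with LiAlH(OtBu)3 can then give only one product, 4-hydroxy-2,3-bis[3,4,5-tris(benzyloxy)phenoxy]cyclobut-2-en-1-one F8. Silylation (TBSOTf, 2,6-lutidine) would give 4-(tert-butyldimethylsilyloxy)-2,3-bis[3,4,5-tris(benzyloxy)phenoxy]cyclobut-2-en-1-one F9. In F9 only the aryloxy group on C3 is a vinylogous aryl ester; addition–elimination with benzyl alcohol 7 (DBU, CH2Cl2, 0 °C) should exchange it for benzyloxy, leave the C2 aryloxy group in place, give 11 and release one equivalent of 4 for recycling.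

3. Step 14 (terminal ynol ether). The terminal aryl ethynyl ether may oligomerise during work-up and concentration, or the benzyl ethers may be metalated by excess n-BuLi during a slow reaction. The fallback avoids the free terminal alkyne; it sets out from acetylide 21 (generated as in step 14) and comes back at 27. Quenching 21 with Me3SiCl instead of methanol would give the storable (trimethylsilyl)ethynyl 2,4,6-tris(benzyloxy)phenyl ether F10. Heating F10 with 11 as in step 15 should place the silyl group on C6 and give 3-(benzyloxy)-2-(tert-butyldimethylsilyloxy)-6-(trimethylsilyl)-5-[2,4,6-tris(benzyloxy)phenoxy]-4-[3,4,5-tris(benzyloxy)phenoxy]phenol F11. Ipso-protodesilylation of this electron-rich arylsilane (CF3CO2H, CH2Cl2, 0 °C) then gives 27.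

**Further compounds**

F1 | step 15 | 2-bromo-3,4,5-tris(benzyloxy)benzaldehyde | O=Cc1cc(OCc2ccccc2)c(OCc2ccccc2)c(OCc2ccccc2)c1Br
F2 | step 15 | 3,4,5-tris(benzyloxy)-2-[3,4,5-tris(benzyloxy)phenoxy]benzaldehyde | O=Cc1cc(OCc2ccccc2)c(OCc2ccccc2)c(OCc2ccccc2)c1Oc1cc(OCc2ccccc2)c(OCc2ccccc2)c(OCc2ccccc2)c1
F3 | step 15 | 3,4,5-tris(benzyloxy)-2-[3,4,5-tris(benzyloxy)phenoxy]phenyl formate | O=COc1cc(OCc2ccccc2)c(OCc2ccccc2)c(OCc2ccccc2)c1Oc1cc(OCc2ccccc2)c(OCc2ccccc2)c(OCc2ccccc2)c1
F4 | step 15 | 3,4,5-tris(benzyloxy)-2-[3,4,5-tris(benzyloxy)phenoxy]phenol | Oc1cc(OCc2ccccc2)c(OCc2ccccc2)c(OCc2ccccc2)c1Oc1cc(OCc2ccccc2)c(OCc2ccccc2)c(OCc2ccccc2)c1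
F5 | step 15 | 2-iodo-1,3,5-tris(benzyloxy)benzene | Ic1c(OCc2ccccc2)cc(OCc2ccccc2)cc1OCc1ccccc1
F6 | step 15 | 1,2,3-tris(benzyloxy)-5-[2,4,6-tris(benzyloxy)phenoxy]-4-[3,4,5-tris(benzyloxy)phenoxy]benzene | c1(Oc2c(OCc3ccccc3)cc(OCc3ccccc3)cc2OCc2ccccc2)cc(OCc2ccccc2)c(OCc2ccccc2)c(OCc2ccccc2)c1Oc1cc(OCc2ccccc2)c(OCc2ccccc2)c(OCc2ccccc2)c1
F7 | step 7 | 3,4-bis[3,4,5-tris(benzyloxy)phenoxy]cyclobut-3-ene-1,2-dione | O=C1C(=O)C(Oc2cc(OCc3ccccc3)c(OCc3ccccc3)c(OCc3ccccc3)c2)=C1Oc1cc(OCc2ccccc2)c(OCc2ccccc2)c(OCc2ccccc2)c1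
F8 | step 7 | 4-hydroxy-2,3-bis[3,4,5-tris(benzyloxy)phenoxy]cyclobut-2-en-1-one (racemic) | O=C1C(Oc2cc(OCc3ccccc3)c(OCc3ccccc3)c(OCc3ccccc3)c2)=C(Oc2cc(OCc3ccccc3)c(OCc3ccccc3)c(OCc3ccccc3)c2)C1O
F9 | step 7 | 4-(tert-butyldimethylsilyloxy)-2,3-bis[3,4,5-tris(benzyloxy)phenoxy]cyclobut-2-en-1-one (racemic) | O=C1C(Oc2cc(OCc3ccccc3)c(OCc3ccccc3)c(OCc3ccccc3)c2)=C(Oc2cc(OCc3ccccc3)c(OCc3ccccc3)c(OCc3ccccc3)c2)C1O[Si](C)(C)C(C)(C)C
F10 | step 14 | (trimethylsilyl)ethynyl 2,4,6-tris(benzyloxy)phenyl ether | C[Si](C)(C)C#COc1c(OCc2ccccc2)cc(OCc2ccccc2)cc1OCc1ccccc1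
F11 | step 14 | 3-(benzyloxy)-2-(tert-butyldimethylsilyloxy)-6-(trimethylsilyl)-5-[2,4,6-tris(benzyloxy)phenoxy]-4-[3,4,5-tris(benzyloxy)phenoxy]phenol | Oc1c([Si](C)(C)C)c(Oc2c(OCc3ccccc3)cc(OCc3ccccc3)cc2OCc2ccccc2)c(Oc2cc(OCc3ccccc3)c(OCc3ccccc3)c(OCc3ccccc3)c2)c(OCc2ccccc2)c1O[Si](C)(C)C(C)(C)C
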